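Points of over-reaction product gained per day for each point of ring standing: that is the unit I would examine this flask in.

| flask | starting material | activator | remark | time |
|---|---|---|---|---|
| maple | 0.80 M | 0.53 equiv (in portions, 2) | run made earlier; portions every 5.0 h |  |
| elm | 0.80 M | 0.79 equiv (in portions, 2) | run made earlier; portions every 5.0 h |  |
| flask | 0.80 M | 1.05 equiv (in portions, 2) | the portions of activator follow each other after 5.0 h, the first at the start | 2.5 d |

- maple (time / d: starting material / %, ring / %, over-reaction product / %): 0.250: 32.8, 5.1, 0.8; 0.500: 20.5, 10.6, 4.1; 1.25: 16.7, 9.0, 17.3; 3.00: 13.9, 3.2, 32.2
- elm (time / d: starting material / %, ring / %, over-reaction product / %): 0.833: 14.0, 15.1, 14.3; 1.67: 10.1, 10.3, 29.7; 2.50: 7.6, 6.6, 40.6; 3.00: 6.2, 5.9, 45.0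

(scatter of a reading: 0.5 percentage points)

1. the state of affairs at 2.5 d: stopped, and by what, or still going (forward and back rates have come level / it is still moving / all of the starting material has reacted / the activator has run out first)
2. part of the starting material gone at 2.5 d
3. the ring standing at 2.5 d, as a percentage of the starting material charged
4. the over-reaction product standing at 2.5 d, as a percentage of the starting material charged

- the numbers in the tables scatter by 0.5 percentage points (one standard deviation)
- what has gone from starting material into another species counts as reacted, even if it can come back
- the reaction counts as stopped when no species that holds the starting material changes by six tenths of a point or more over the second half of the time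

**Which concentration sets the speed of over-reaction product?** Try c(ring). In the elm run, over-reaction product gains 11 percentage points between 1.67 d and 2.50 d, while ring averages 8.45%. That gives the ring clock 1.55 /d, the points gained per day per point of ring standing, a first-order rate constant read from the readings.

**Why not the activator?** In the maple run, with 0.53 equiv of activator against 0.79 equiv in elm, the same quotient, taken from 1.25 d to 3.00 d, comes out at 1.40 /d. The charge and the time window both differ, and the two readings lie 0.150 /d apart, so I take the speed as first order in c(ring).

**Ring in the new flask is unknown. What use is the clock?** Hold elm's 6.6% of ring as a plain figure through the second half of 2.5 d. As an estimate, the clock then gives 13 points, far more than the scatter of 0.5 points. Over-reaction product holds starting material, so I say the new flask is still moving.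

The forecast's answer was "it is still moving", with 96.5% gone, 8% ring and 51% over-reaction product, noting “over-reaction product still gains roughly 10 points per day at this stage”.

The flask's answer is "it is still moving", with 95.3% gone, 7.37% ring and 48.2% over-reaction product.

    starting material + activator → activated form (k = 0.00364 /M/min)
    activated form → ring (k = 0.0189 /min)
    starting material + activated form → open dimer (k = 0.0276 /M/min)
    ring → over-reaction product (k = 0.00105 /min)
    starting material ⇌ dormant form (K = 2.00, k = 0.00317 /min)

Just before the last addition, at 0.208 d, the flask held 31.9% starting material, 1.30% activated form and 40.3% dormant form. In the second half of the time, ring went on to over-reaction product and stood at 15.1% at 1.25 d and 7.37% at 2.50 d. On that mean ring the clock gives 22 points for this second half, and the flask's over-reaction product rose from 27.5% to 48.2%.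

The same flask read at 15 h holds 18.0% ring and 11.5% over-reaction product, and read at 25 h it holds 16.5% ring. The clock therefore gives 22.6% at 25 h, and the neighbour computed at that time stands at 22.5%.

The numbers in the tables come from a simulation on assumed constants, and the scatter is random.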